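# Filixic acid ABP (CNP0315613.0): synthesis proposal

## The problem

Compound 16 is a linear trimer of three polyketide-type six-membered rings and has no stereocentre. Ring B, in the middle, is an aromatic butanoylphloroglucinol with butanoyl on C1 and hydroxyl on C2, C4 and C6. Ring A (C1'–C6') is an enolized 1,3,5-trione with acetyl on C2' and CMe2 at C4', and its C6' hangs by a CH2 group from C3 of ring B. Ring C (C1''–C6'') is the propanoyl analogue, and its C6'' hangs by a second CH2 from C5. No ring resists closure, so the difficulty is placement. C3 and C5 of ring B are equivalent until one is substituted, and rings A and C differ by one CH2 far from the reacting carbon. No reagent can tell the partners apart, and the wrongly assembled homologues (A-B-A, C-B-C) could hardly be separated from 16.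

Each aryl–CH2–C(enol) bridge is a vinylogous Michael adduct. Base or heat reverses it to a methylene quinone methide and a free ring (the rottlerone change), which would scramble rings A and C. Strong acid dehydrates the bridge region to xanthene-type ethers. The closing steps must therefore be mild and must not depend on bridge formation at a finished ring B.

One feature makes another plan possible. The enol oxygen on C5' forms the chain O–C5'=C6'–CH2–C3–C2, and the oxygen on C5'' forms O–C5''=C6''–CH2–C5–C6. Each chain closes to a six-membered enol lactone as long as C2 or C6 is still a carboxyl carbon. These enols are about as acidic as a carboxylic acid, so such a lactone is an internal active ester. Ring B alternates C–OH and C–substituent and is therefore a cyclized tetraketide. It can be built last, between rings A and C, from malonyl units that these rings carry and activate themselves.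

## Retrosynthesis

**Ring B, bonds C1–C6 and C1–C2 (16 ⇒ 15 ⇒ 14 + 12).**
- The neighbouring cuts are the four bridge bonds. They are the labile bonds, and making them on a finished ring B is where placement is lost.
- C1 is the only ring B carbon whose own substituent (the butanoyl carbonyl) makes it a soft, doubly activated nucleophile, so both of its ring bonds can be made by mild enolate acylation.
- Opening C1–C6 gives tetraketide lactone 15, an isomer of 16. Opening C1–C2 gives bis-lactone ketone 14 and the six-carbon salt 12.
- 14 has no aromatic ring and no butanoyl chain, and C2 and C6 are both held as enol lactones on rings A and C.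
- The forward reaction needs two C-acylations at one carbon, the first decarboxylative and the second intramolecular, with carbon preferred over oxygen in the closure.
- 12 must come last. A butanoylacetyl group on a single malonyl unit would place an enol oxygen six atoms from an active ester and would close to a pyranone. In 14 no oxygen is so placed.

**Bond C3–C4 (14 ⇒ 13 + 8, 13 ⇐ 10).**
- 14 is an unsymmetrical 2,4-disubstituted 3-oxoglutaric bis(enol ester). Cutting next to its ketone gives two nearly identical halves, lactone acids 8 (ring A) and 10 (ring C), each carrying one outer ring, one bridge and a malonyl unit.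
- The alternative cut C4–C5 is the mirror image and offers nothing more.
- Placement becomes a matter of role and not of reagent selectivity. 10 is activated at its free carboxyl as imidazolide 13 and can only be the electrophile. 8 keeps its free carboxyl and can only be the decarboxylative nucleophile.
- The forward reaction is a decarboxylative Claisen condensation that tolerates the lactones. Attack at either carbonyl on C5 of 13 gives the same connectivity.

**Bridge bonds C6'–CH2 and CH2–C3, and the lactone C–O bond (8 ⇒ 7 ⇒ 2 + 5 + 6; likewise 10 ⇒ 9 ⇒ 4 + 5 + 6).**
- Each lactone acid falls apart into an acylfilicinic acid (2 or 4), formaldehyde 5 and Meldrum's acid 6.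
- The bridges are thus still made by Michael chemistry, but in separate flasks that each hold only one kind of outer ring. Reversibility therefore cannot mix rings A and C.
- The forward reaction is a three-component condensation. Only the crossed Michael adduct (7 or 9) has an irreversible exit, because the flanking enol OH opens the acylal.

**Quaternary carbons C4' and C4'' (2 ⇒ 1, 4 ⇒ 3), and 12 ⇒ 11.**
- The gem-dimethyl trione rings come from the commercial acylphloroglucinols 1 and 3 by dearomatizing double C-methylation. This is shorter than any open-chain construction.
- Salt 12 comes from commercial β-keto ester 11 by saponification.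

## Roads not taken

**Alternative 1:** (the obvious route)
- Cut: both bridges at ring B, which gives the three finished rings 2, 4 and 2,4,6-trihydroxybutyrophenone A1.
- Forward key step: condensation with 5 in dilute alkali, or Mannich base/quinone methide alkylation, first to the two-ring compound A2 (ring C–CH2–ring B) and then to 16.
- Why the chosen plan is better:
  - The first bridge makes ring B richer in electrons, so double substitution competes.
  - The second bridge is made in a medium in which the first is reversible, with ring A and ring C donors in the same flask. That medium is the setting of the rottlerone change.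
  - Any error appears as a homologue of 16 that differs by one CH2.
  - The chosen plan has the same step count but fixes placement by connectivity.

**Alternative 2:**
- Cut: C2–C3 and C5–C6 of ring B, and also C1–butanoyl.
- Forward key step: two successive Michael additions of 2 and 4 to penta-1,4-dien-3-one A3 (or a masked form) would give ketone A4. An Effenberger-type [3+3] cyclization with malonyl dichloride A5 would then close ring B.
- Why the chosen plan is better:
  - The plan is short, but it needs α,α'-diacylation of a plain dialkyl ketone. After the first acylation the ketone enol oxygen lies six atoms from the acid chloride, so a pyranone is the normal result.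
  - The free enols of rings A and C add to the ketone of A4 to form a spiroketal, and after aromatization they would stay as xanthene-type ethers.
  - The butanoyl group would have to be introduced at the end under Lewis acid, which the bridges do not tolerate.
  - In the chosen plan every nucleophilic carbon is doubly activated, and the enol oxygens are used as leaving groups.

**Alternative 3:**
- Cut: rings A and C, each into a β-diketone arm and a dimethylmalonyl unit.
- Forward key step: a twofold [3+3] annulation of the tri-O-benzyl core A6 with dimethylmalonyl dichloride A7, followed by hydrogenolysis.
- Why the chosen plan is better: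
  - The bridges would be safe, since an aryl anion cannot leave. The desymmetrization is only moved, however, to the attachment of an acetylacetone-type and a propanoylacetone-type arm to a symmetric core.
  - Each annulation needs one acylation at a non-activated CH2 and competes with O-acylation to pyrandiones.
  - Three protecting groups and a long run-up to A6 are required.
  - The chosen plan builds one ring instead of two and needs no protecting group.

Key step: step 6

Assumption: all enolized tricarbonyl units are drawn in the tautomer of the target SMILES. Lactones 8 and 10 are drawn closed on the enol oxygen next to the CMe2 carbon; the isomer closed on the other flanking oxygen would behave the same way, because this C–O bond is cleaved again in step 6.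

## Steps

Step 1
Reactants: 1 2,4,6-trihydroxyacetophenone
Product: 2 acetylfilicinic acid (2-acetyl-3,5-dihydroxy-4,4-dimethylcyclohexa-2,5-dien-1-one)
Conditions: MeI (2.2 equiv), NaOMe (3.2 equiv), MeOH, 0 → 23 °C; then 1 M HCl
Reagents that add atoms: iodomethane, CI
Why: Alkylative dearomatization of an acylphloroglucinolate: after the first C-methylation the methylated carbon is the most electron-rich one and should be methylated again, which creates C4' and breaks aromaticity. The product sits as a delocalized, weakly nucleophilic enolate, so limiting MeI should hold back a third methylation.

Step 2
Reactants: 3 2,4,6-trihydroxypropiophenone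
Product: 4 propanoylfilicinic acid (3,5-dihydroxy-4,4-dimethyl-2-propanoylcyclohexa-2,5-dien-1-one)
Conditions: MeI (2.2 equiv), NaOMe (3.2 equiv), MeOH, 0 → 23 °C; then 1 M HCl
Reagents that add atoms: iodomethane, CI
Why: Same alkylative dearomatization as in step 1; the longer acyl chain lies away from the reacting carbon and should not change the course.

Step 3
Reactants: 2 acetylfilicinic acid; 5 formaldehyde (as paraformaldehyde); 6 Meldrum's acid (2,2-dimethyl-1,3-dioxane-4,6-dione)
Product: 8 ring A lactone acid (6-acetyl-7-hydroxy-8,8-dimethyl-2,5-dioxo-3,4,5,8-tetrahydro-2H-chromene-3-carboxylic acid; racemic), via Michael adduct 7 (not isolated)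
Conditions: 5 (1.0 equiv), 6 (1.0 equiv), Et3N (0.1 equiv), 4 Å molecular sieves, MeCN, 23 → 45 °C
Reagents that add atoms: none
Why: Three-component Knoevenagel–Michael–lactonization, a known reaction type for cyclic 1,3-dicarbonyl compounds, aldehydes and Meldrum's acid; the homo-adducts form reversibly, and only crossed adduct 7 can leave the equilibrium, by attack of its C5' enol OH on an acylal carbonyl. The temperature is kept below that of malonic half-ester decarboxylation so that the carboxyl group should survive; the new centre at C3 is racemic, labile and lost in step 6.

Step 4
Reactants: 4 propanoylfilicinic acid; 5 formaldehyde (as paraformaldehyde); 6 Meldrum's acid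
Product: 10 ring C lactone acid (7-hydroxy-8,8-dimethyl-2,5-dioxo-6-propanoyl-3,4,5,8-tetrahydro-2H-chromene-3-carboxylic acid; racemic), via Michael adduct 9 (not isolated)
Conditions: 5 (1.0 equiv), 6 (1.0 equiv), Et3N (0.1 equiv), 4 Å molecular sieves, MeCN, 23 → 45 °C
Reagents that add atoms: none
Why: Same Knoevenagel–Michael–lactonization as in step 3, run in its own flask so that ring C never meets a ring A donor while its bridge is reversible. The centre at C5 is racemic, labile and lost in step 6.

Step 5
Reactants: 11 ethyl 3-oxohexanoate
Product: 12 potassium 3-oxohexanoate
Conditions: KOH (1.0 equiv), H2O–EtOH, 0 → 23 °C; freeze-drying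
Reagents that add atoms: potassium hydroxide, [K+].[OH-]
Why: Saponification of a β-keto ester; the carboxylate salt, unlike the free acid, has no proton for the cyclic decarboxylation pathway and should be storable cold.

Step 6
Reactants: 10 ring C lactone acid; 8 ring A lactone acid; 12 potassium 3-oxohexanoate
Product: 16 filixic acid ABP, via acyl imidazolide 13 (not isolated), via bis-lactone ketone 14 (not isolated), via tetraketide lactone 15 (not isolated)
Conditions: a) 10, 1,1'-carbonyldiimidazole (CDI, 1.05 equiv), THF, 0 → 23 °C; b) 8, MgCl2 (2.5 equiv), Et3N (4 equiv), MeCN–THF, 0 → 23 °C, then the solution from a); c) 12 (1.2 equiv), MgCl2 (1.5 equiv), Et3N (2 equiv), 23 → 40 °C; cold 1 M HCl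
Reagents that add atoms: none
Why: Proposed new method: the closest known reaction types are the Masamune–Brooks decarboxylative Claisen condensation (which gives unsymmetrical 3-oxoglutarates from a malonic half-ester imidazolide and a magnesium malonate half-ester), the C-acylation of magnesium β-diketonates under MgCl2/Et3N soft enolization, and the biomimetic Claisen cyclization of 3,5,7-triketo esters to acylphloroglucinols; what is new is running them in one flask with enol lactones as acyl donors. CDI converts the free carboxyl of 10 into 13, and the magnesium enolate of 8 is acylated at C3 and loses CO2 to give 14, in which C2 and C6 are still active enol esters and no oxygen nucleophile can reach them through a five- or six-membered ring. The magnesium enolate of 12 then takes up one lactone carbonyl (directly, through the acyl imidazole formed with liberated imidazole, or through the acylketene formed by E1cB loss of the ring enolate), loses CO2 and gives β-diketone 15. Ring B closes by a 6-exo-trig Dieckmann-type attack of C1 of the chelated β-diketonate on the remaining lactone carbonyl, and tautomerization to the arene makes the closure irreversible. Placement needs no reagent control, because only 8 has a free carboxylate and can be the nucleophile, only 13 is doubly activated, and attack on either carbonyl of 13 or either lactone of 14 gives the same connectivity, so ring A ends on C3 and ring C on C5 by construction. The selectivity that the step does need is C- over O-acylation in the last closure (attack by the C2 enol oxygen would give a 4-hydroxy-2-pyranone), and chelation of both β-diketone oxygens to divalent magnesium is what should secure it. No stereocentre is formed that lasts, since C3 and C5 of 14 and 15 are labile and become sp2. The medium is a weak amine base near room temperature, far from the conditions under which the bridges exchange.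

## Compound list

1 | 2,4,6-trihydroxyacetophenone | CC(=O)c1c(O)cc(O)cc1O | starting material
2 | acetylfilicinic acid | CC(=O)C1=C(O)C(C)(C)C(O)=CC1=O | intermediate
3 | 2,4,6-trihydroxypropiophenone | CCC(=O)c1c(O)cc(O)cc1O | starting material
4 | propanoylfilicinic acid | CCC(=O)C1=C(O)C(C)(C)C(O)=CC1=O | intermediate
5 | formaldehyde (used as paraformaldehyde) | C=O | starting material
6 | Meldrum's acid (2,2-dimethyl-1,3-dioxane-4,6-dione) | CC1(C)OC(=O)CC(=O)O1 | starting material
7 | Michael adduct of ring A, 5-substituted Meldrum's acid (not isolated) | CC(=O)C1=C(O)C(C)(C)C(O)=C(CC2C(=O)OC(C)(C)OC2=O)C1=O | intermediate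
8 | ring A lactone acid (racemic) | CC(=O)C1=C(O)C(C)(C)C2=C(CC(C(=O)O)C(=O)O2)C1=O | intermediate
9 | Michael adduct of ring C, 5-substituted Meldrum's acid (not isolated) | CCC(=O)C1=C(O)C(C)(C)C(O)=C(CC2C(=O)OC(C)(C)OC2=O)C1=O | intermediate
10 | ring C lactone acid (racemic) | CCC(=O)C1=C(O)C(C)(C)C2=C(CC(C(=O)O)C(=O)O2)C1=O | intermediate
11 | ethyl 3-oxohexanoate | CCCC(=O)CC(=O)OCC | starting material
12 | potassium 3-oxohexanoate | CCCC(=O)CC(=O)[O-].[K+] | intermediate
13 | acyl imidazolide of 10 (not isolated) | CCC(=O)C1=C(O)C(C)(C)C2=C(CC(C(=O)n3ccnc3)C(=O)O2)C1=O | intermediate
14 | bis-lactone ketone, 2,4-disubstituted 3-oxoglutaric bis(enol lactone) (labile diastereomer mixture, not isolated) | CC(=O)C1=C(O)C(C)(C)C2=C(CC(C(=O)C3CC4=C(OC3=O)C(C)(C)C(O)=C(C(=O)CC)C4=O)C(=O)O2)C1=O | intermediate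
15 | tetraketide lactone (labile diastereomer mixture, not isolated) | CCCC(=O)CC(=O)C(CC1=C(O)C(C)(C)C(O)=C(C(C)=O)C1=O)C(=O)C2CC3=C(OC2=O)C(C)(C)C(O)=C(C(=O)CC)C3=O | intermediate
16 | filixic acid ABP (CNP0315613.0) | CCCC(=O)c1c(O)c(CC2=C(O)C(C)(C)C(O)=C(C(C)=O)C2=O)c(O)c(CC2=C(O)C(C)(C)C(O)=C(C(=O)CC)C2=O)c1O | target

## Step count and risks

Total step count: 6.
Longest linear sequence: 3 steps (1 → 2 → 8 → 16, or 3 → 4 → 10 → 16).

**Step 6 (key step, proposed new method).**
- The most likely failure is closure of 15 through the C2 enol oxygen instead of C1, because lactonization of activated polyketo chains is fast. That would stop the sequence at a pyranone isomer.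
- The magnesium enolate of 8 may attack the lactone of a second molecule of 8, which would put two A rings on one chain.
- 12 may lose CO2 before it is acylated.
- Once the lactones are open, slow retro-Michael exchange of the bridges may set in.
- Fallback: give up the ring construction and use known Mannich base/quinone methide chemistry. It sets out from 2 and 4 and comes back at 16.
  - 2 is aminomethylated with 5 and dimethylamine to give the Mannich base 6'-(dimethylaminomethyl)acetylfilicinic acid F1.
  - F1 is warmed in acetate-buffered MeCN with a several-fold excess of commercial A1 to give the two-ring compound norflavaspidic acid AB F2, and the excess A1 is washed out.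
  - 4 is converted in the same way into the Mannich base 6''-(dimethylaminomethyl)propanoylfilicinic acid F3.
  - F2 and F3 are combined under the same buffered conditions at the lowest workable temperature to give 16.

**Step 3.**
- The most likely failure is loss of CO2 from the malonic half ester during lactonization, because an enol ester stabilizes the carbanion left behind. That would remove the carboxyl that step 6 needs.
- Precipitation of the homo-adduct of 2 would take it out of the equilibrium.
- The water formed may reopen the lactone.
- Fallback: avoid both 5 and heat. It sets out from 2 and comes back at 8.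
  - 2 is added under catalytic base to di-tert-butyl methylenemalonate, a known isolable acceptor, to give the diester F4.
  - CF3CO2H in CH2Cl2 cleaves both tert-butyl esters to give the malonic acid F5.
  - One equivalent of 1-ethyl-3-(3-dimethylaminopropyl)carbodiimide hydrochloride at 0 °C closes one carboxyl onto the C5' enol to give 8.

**Step 4.**
- The processes that threaten step 3 apply here as well: early decarboxylation, removal of 4 as its homo-adduct, and hydrolysis of the lactone.
- Fallback: it sets out from 4 and comes back at 10. Conjugate addition of 4 to di-tert-butyl methylenemalonate gives the diester F6, acid cleavage gives the malonic acid F7, and carbodiimide lactonization gives 10.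

**Step 5.**
- The most likely failure is decarboxylation during concentration and drying if the pH drops, since the free β-keto acid fragments near room temperature. Incomplete drying would also carry water into step 6.
- Fallback: reach the acid without water or base. It sets out from 11 and comes back at 15.
  - 11 is transesterified with benzyl alcohol in refluxing toluene to give benzyl 3-oxohexanoate F8.
  - F8 is hydrogenolysed (H2, Pd/C, EtOAc, 0 °C) to give 3-oxohexanoic acid F9.
  - The filtered cold solution of F9 is used at once in part c) of step 6 in place of 12, with one more equivalent of Et3N.

## Further compounds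

F1 | step 6 | 6'-(dimethylaminomethyl)acetylfilicinic acid | CC(=O)C1=C(O)C(C)(C)C(O)=C(CN(C)C)C1=O
F2 | step 6 | norflavaspidic acid AB (ring A–CH2–ring B) | CCCC(=O)c1c(O)cc(O)c(CC2=C(O)C(C)(C)C(O)=C(C(C)=O)C2=O)c1O
F3 | step 6 | 6''-(dimethylaminomethyl)propanoylfilicinic acid | CCC(=O)C1=C(O)C(C)(C)C(O)=C(CN(C)C)C1=O
F4 | step 3 | di-tert-butyl 2-[(3-acetyl-2,4-dihydroxy-5,5-dimethyl-6-oxocyclohexa-1,3-dien-1-yl)methyl]malonate | CC(=O)C1=C(O)C(C)(C)C(O)=C(CC(C(=O)OC(C)(C)C)C(=O)OC(C)(C)C)C1=O
F5 | step 3 | 2-[(3-acetyl-2,4-dihydroxy-5,5-dimethyl-6-oxocyclohexa-1,3-dien-1-yl)methyl]malonic acid | CC(=O)C1=C(O)C(C)(C)C(O)=C(CC(C(=O)O)C(=O)O)C1=O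
F6 | step 4 | di-tert-butyl 2-[(2,4-dihydroxy-5,5-dimethyl-6-oxo-3-propanoylcyclohexa-1,3-dien-1-yl)methyl]malonate | CCC(=O)C1=C(O)C(C)(C)C(O)=C(CC(C(=O)OC(C)(C)C)C(=O)OC(C)(C)C)C1=O
F7 | step 4 | 2-[(2,4-dihydroxy-5,5-dimethyl-6-oxo-3-propanoylcyclohexa-1,3-dien-1-yl)methyl]malonic acid | CCC(=O)C1=C(O)C(C)(C)C(O)=C(CC(C(=O)O)C(=O)O)C1=O
F8 | step 5 | benzyl 3-oxohexanoate | CCCC(=O)CC(=O)OCc1ccccc1
F9 | step 5 | 3-oxohexanoic acid | CCCC(=O)CC(=O)O
A1 | alternative 1 | 2,4,6-trihydroxybutyrophenone | CCCC(=O)c1c(O)cc(O)cc1O
A2 | alternative 1 | two-ring compound ring C–CH2–ring B | CCCC(=O)c1c(O)cc(O)c(CC2=C(O)C(C)(C)C(O)=C(C(=O)CC)C2=O)c1O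
A3 | alternative 2 | penta-1,4-dien-3-one | C=CC(=O)C=C
A4 | alternative 2 | 1-(ring A)-5-(ring C)pentan-3-one | CC(=O)C1=C(O)C(C)(C)C(O)=C(CCC(=O)CCC2=C(O)C(C)(C)C(O)=C(C(=O)CC)C2=O)C1=O
A5 | alternative 2 | malonyl dichloride | O=C(Cl)CC(=O)Cl
A6 | alternative 3 | tri-O-benzyl butanoylphloroglucinol with a 3,5-dioxohexyl and a 3,5-dioxoheptyl arm | CCCC(=O)c1c(OCc2ccccc2)c(CCC(=O)CC(C)=O)c(OCc2ccccc2)c(CCC(=O)CC(=O)CC)c1OCc1ccccc1
A7 | alternative 3 | dimethylmalonyl dichloride | CC(C)(C(=O)Cl)C(=O)Cl
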